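**Retrosynthetic overview**
1. Briarane numbering: C1 is the quaternary fusion carbon, C2–C9 run round the ten-membered ring, C10 is the fusion CH, C11–C14 complete the cyclohexene, C16 is the exocyclic CH2, and C17–C19 are the lactone carbons. Endgame: C6–Cl by invertive chlorination of a 6-alcohol, the lactone by acid closure of O7 on a C19 amide, and the 3Z-alkene from a ring alkyne.
2. Key disconnection: the C1–C10 fusion bond. With C9 as a ketone, the target holds the γ,δ-unsaturated ketone array C9(=O)–C10–C1–C14=C13, which runs through both carbocycles next to O12. Its Claisen antecedent is the allyl vinyl ether C10=C9–O–C13–C14=C1.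
3. That antecedent is a 3,4-dihydro-2H-pyran (O, C9–C13) bridged 2,6 by C14 and C1–C8, which is a twelve-membered oxacycle (C1–C9, O, C13, C14). One [3,3] shift turns the pyran into the cyclohexene and contracts the twelve-membered ring to the ten-membered ring.
4. The macrocycle comes from ring-closing alkyne metathesis at C3≡C4. C8–C9 is made by acylating a lithiated dihydropyran with a D-tartrate Weinreb amide (C4–C8, C16). C17–C19 come from a chelation-controlled propionamide aldol.
5. Ring order: dihydropyranone (RCM), then the twelve-membered ring (alkyne metathesis), then cyclohexene plus ten-membered ring (Claisen), then the γ-lactone.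

Key step: step 21

Assumption: the facial sense of (+)-Ipc2BOMe and of (S,S)-ProPhenol is taken from their behaviour with simple aldehydes. If either is reversed on these substrates, the antipodal reagent is used.

Step 1
Reactants: 1 propargyl alcohol
Product: 3 (Z)-3-iodo-2-methylprop-2-en-1-ol, via alkenylmagnesium alkoxide 2 (not isolated)
Conditions: MeMgBr (3 equiv), CuI (10 mol%), Et2O, −10 °C to rt; then I2, THF, 0 °C
Reagents that add atoms: methylmagnesium bromide C[Mg]Br; iodine II
Why: Copper-catalysed, alkoxide-directed anti-carbomagnesiation of the alkyne and iodinolysis with retention place iodine cis to CH2OH, which fixes the Z geometry of the later C14=C1 alkene.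

Step 2
Reactants: 3 (Z)-3-iodo-2-methylprop-2-en-1-ol
Product: 4 (Z)-triethyl[(3-iodo-2-methylprop-2-enyl)oxy]silane
Conditions: Et3SiCl, imidazole, CH2Cl2, 0 °C
Reagents that add atoms: chlorotriethylsilane CC[Si](Cl)(CC)CC
Why: Standard silylation of a primary alcohol, with the triethylsilyl ether chosen because it can later be oxidised directly under Swern conditions.

Step 3
Reactants: 4 (Z)-triethyl[(3-iodo-2-methylprop-2-enyl)oxy]silane
Product: 6 (Z)-3-methyl-4-(triethylsilyloxy)but-2-enal, via Z-alkenyllithium 5 (not isolated)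
Conditions: t-BuLi (2.1 equiv), Et2O, −78 °C; DMF; aq. NH4Cl
Reagents that add atoms: N,N-dimethylformamide CN(C)C=O
Why: Iodine–lithium exchange keeps the alkene geometry at −78 °C, and formylation of the alkenyllithium with DMF should give the Z-enal (C13 aldehyde).

Step 4
Reactants: 7 allyl alcohol
Product: 8 allyl 2-(trimethylsilyl)ethoxymethyl (SEM) ether
Conditions: SEMCl, i-Pr2NEt, CH2Cl2, 0 °C to rt
Reagents that add atoms: 2-(trimethylsilyl)ethoxymethyl chloride C[Si](C)(C)CCOCCl
Why: O-alkylation (SEM protection) of allyl alcohol gives the ether needed for the alkoxyallylboration.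

Step 5
Reactants: 8 allyl SEM ether; 6 (Z)-3-methyl-4-(triethylsilyloxy)but-2-enal
Product: 10 (3S,4S,5Z)-6-methyl-3-(SEM-oxy)-7-(triethylsilyloxy)hepta-1,5-dien-4-ol, via Z-alkoxyallylborane 9 (not isolated)
Conditions: 8, s-BuLi, THF, −78 °C; (+)-Ipc2BOMe; BF3·OEt2; then 6, −78 °C; H2O2, pH 7 buffer, 0 °C
Reagents that add atoms: none
Why: Brown alkoxyallylboration, in which the Z-γ-alkoxyallylborane reacts through a Zimmerman–Traxler chair to give the syn C12/C13 diol monoether and the isopinocampheyl groups from (−)-α-pinene select the aldehyde face that gives 13S.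

Step 6
Reactants: 10 syn-diol monoether
Product: 11 O13-acrylate of 10
Conditions: acryloyl chloride, i-Pr2NEt, CH2Cl2, −20 °C
Reagents that add atoms: acryloyl chloride C=CC(=O)Cl
Why: Acylation of the only free hydroxyl installs C9 and C10 as an acrylate ester.

Step 7
Reactants: 11 acrylate
Product: 12 (5S,6S)-5-(SEM-oxy)-6-[(Z)-2-methyl-3-(triethylsilyloxy)prop-1-enyl]-5,6-dihydro-2H-pyran-2-one
Conditions: second-generation Grubbs catalyst RuCl2(=CHPh)(PCy3)(SIMes) (5 mol%), CH2Cl2, 40 °C
Reagents that add atoms: none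
Why: Ring-closing metathesis of the acrylate and the monosubstituted vinyl group closes the six-membered unsaturated lactone, while the trisubstituted C14=C1 alkene is too hindered to take part.

Step 8
Reactants: 12 dihydropyranone
Product: 13 (4R,5S,6S)-4-methyl δ-lactone (C11 methyl trans to O12 and to the C13 alkenyl group)
Conditions: MeLi, CuI, Et2O, −78 to −30 °C
Reagents that add atoms: lithium dimethylcuprate [Li+].C[Cu-]C
Why: Gilman cuprate 1,4-addition to the unsaturated δ-lactone occurs anti to the cis-disposed C12 and C13 substituents and so sets C11.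

Step 9
Reactants: 13 4-methyl δ-lactone
Product: 14 Z-enal lactone (C2 aldehyde)
Conditions: (COCl)2, DMSO, CH2Cl2, −78 to −35 °C; Et3N
Reagents that add atoms: none
Why: Swern oxidation cleaves and oxidises a primary triethylsilyl ether in one operation, spares the SEM acetal and the lactone, and keeps the Z-enal geometry at low temperature.

Step 10
Reactants: 14 Z-enal lactone
Product: 15 (2R)-propargylic alcohol lactone
Conditions: (S,S)-ProPhenol (20 mol%), ZnMe2, propyne, Ph3PO (40 mol%), toluene, 0 °C
Reagents that add atoms: propyne CC#C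
Why: Zinc–ProPhenol-catalysed asymmetric alkynylation of an enal sets C2 under catalyst control, and the lactone is inert to the alkynylzinc species.

Step 11
Reactants: 15 propargylic alcohol lactone
Product: 16 O2-TBS ether of 15
Conditions: TBSCl, imidazole, DMF, rt
Reagents that add atoms: tert-butylchlorodimethylsilane CC(C)(C)[Si](C)(C)Cl
Why: Standard silylation protects the only free hydroxyl for the organometallic steps and for the heating.

Step 12
Reactants: 16 TBS ether lactone
Product: 17 cyclic ketene acetal diphenyl phosphate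
Conditions: KHMDS, (PhO)2P(O)Cl, HMPA, THF, −78 °C
Reagents that add atoms: diphenyl chlorophosphate O=P(Cl)(Oc1ccccc1)Oc1ccccc1
Why: Enolisation of the δ-lactone at its only α-CH2 and O-phosphorylation create the C9=C10 enol ether double bond.

Step 13
Reactants: 17 ketene acetal phosphate
Product: 18 6-(trimethylstannyl)-3,4-dihydro-2H-pyran
Conditions: Pd(PPh3)4 (5 mol%), Me3SnSnMe3, LiCl, THF, 65 °C
Reagents that add atoms: hexamethyldistannane C[Sn](C)(C)[Sn](C)(C)C
Why: Palladium-catalysed stannylation of a ketene acetal phosphate (Stille-type cycle on zerovalent palladium) gives the α-alkoxyalkenylstannane without strong base, and the internal alkyne is too unreactive to be distannylated.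

Step 14
Reactants: 19 dimethyl (4S,5S)-2,2-dimethyl-1,3-dioxolane-4,5-dicarboxylate (D-tartrate acetonide)
Product: 20 (4S,5S)-bis-Weinreb amide
Conditions: MeNH(OMe)·HCl, i-PrMgCl, THF, −20 °C
Reagents that add atoms: N,O-dimethylhydroxylamine hydrochloride CNOC.Cl
Why: Aminolysis of both esters by the magnesium amide gives the C2-symmetric bis-Weinreb amide without touching the two stereocentres that become C6 and C7.

Step 15
Reactants: 20 bis-Weinreb amide
Product: 21 ynone Weinreb amide (C5 ketone)
Conditions: 1-propynylmagnesium bromide (1.05 equiv), THF, −20 °C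
Reagents that add atoms: 1-propynylmagnesium bromide CC#C[Mg]Br
Why: In this Weinreb ketone synthesis one equivalent of Grignard reagent forms a stable chelated adduct, so mono-addition differentiates the two homotopic amide groups.

Step 16
Reactants: 21 ynone Weinreb amide
Product: 22 enyne Weinreb amide (C16 methylene in place)
Conditions: Ph3PCH3Br, KHMDS, THF, −78 to 0 °C
Reagents that add atoms: methyltriphenylphosphonium bromide C[P+](c1ccccc1)(c1ccccc1)c1ccccc1.[Br-]
Why: Wittig methylenation is selective for the ynone over the amide, and C6 is not at risk because the trans-dioxolane is the more stable epimer.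

Step 17
Reactants: 18 stannyl dihydropyran; 22 enyne Weinreb amide
Product: 24 C8 ketone (6-acyl dihydropyran diyne), via C9-lithiated dihydropyran 23 (not isolated)
Conditions: 18, MeLi, THF, −78 °C; then 22, −78 °C
Reagents that add atoms: none
Why: Tin–lithium exchange is faster than any deprotonation, and acylation of the alkenyllithium by the Weinreb amide forms C8–C9 and stops at the ketone.

Step 18
Reactants: 24 C8 ketone
Product: 25 aldol adduct (tertiary C8 alcohol bearing CH(CH3)C(O)NMe2)
Conditions: EtC(O)NMe2, LDA, THF, −78 °C; MgBr2·OEt2; then 24, −78 °C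
Reagents that add atoms: N,N-dimethylpropanamide CCC(=O)N(C)C
Why: Aldol addition of the Z-amide enolate through a magnesium chelate that ties the ketone oxygen to O7 (Cram chelate inside a Zimmerman–Traxler chair, C7 axial) brings C17 in anti to C6, which sets C8, and places the C18 methyl syn to the new hydroxyl, which sets C17.

Step 19
Reactants: 25 aldol adduct
Product: 26 O8-triethylsilyl ether diyne
Conditions: Et3SiOTf, 2,6-lutidine, CH2Cl2, −78 to 0 °C
Reagents that add atoms: triethylsilyl trifluoromethanesulfonate CC[Si](CC)(CC)OS(=O)(=O)C(F)(F)F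
Why: Silyl triflate silylation of the tertiary alcohol under buffered conditions spares the enol ether and blocks retro-aldol cleavage in the later heating.

Step 20
Reactants: 26 diyne
Product: 27 2,6-bridged dihydropyran (twelve-membered ring with C3≡C4 enyne and Z-C14=C1)
Conditions: Mo(≡CC6H4-4-OMe)(OSiPh3)3 (15 mol%), 5 Å molecular sieves, toluene (0.002 M), 80 °C
Reagents that add atoms: none
Why: Ring-closing alkyne metathesis of two methyl-capped alkynes, one of them part of a 1,3-enyne, closes the twelve-membered ring, is driven by uptake of but-2-yne in the sieves, and leaves all alkenes and the enol ether untouched.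

Step 21
Reactants: 27 bridged dihydropyran
Product: 28 bicyclic C9 ketone (ten-membered cycloenyne trans-fused to the cyclohexene)
Conditions: 1,2-dichlorobenzene (0.005 M), N,O-bis(trimethylsilyl)acetamide (0.5 equiv), BHT, base-washed sealed tube, 200 °C
Reagents that add atoms: none
Why: Proposed new method: On heating, the allyl vinyl ether C10=C9–O–C13–C14=C1 should undergo a concerted suprafacial [3,3]-sigmatropic (Claisen) shift that breaks O–C13 and makes C1–C10; the closest known reactions are the thermal rearrangement of 2-alkenyl-3,4-dihydro-2H-pyrans to cyclohex-3-enyl ketones and the Claisen ring contraction of macrolactone ketene acetals, but a 2,6-bridged dihydropyran has not been used. The cyclohexene closes because C10 and C13 are already linked through C11 and C12, so the six-atom array can only fold into a boat, and the ten-membered ring results from the twelve-membered one when O, C13 and C14 leave the ring path and C10 enters it (net contraction by two atoms). C10 is set by the C13 stereocentre, since the alkenyl group can reach only the face of the enol ether on which it stands (cis to O12, trans to the C11 methyl). C1 is set by the Z geometry of C14=C1 in the enforced boat, which puts C15 cis and C2 trans to C9, that is the trans ring fusion. The step needs chemoselectivity for this one [3,3] array and freedom from acid: there is no second 1,5-diene unit, the C3≡C4 alkyne in place of the later Z-alkene excludes a 1,5-hydrogen shift from C2, the C8 silyl ether excludes retro-aldol cleavage, and the silylating scavenger protects the enol ether. Formation of the C9=O bond pays for the added strain of the cyclodecenyne.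

Step 22
Reactants: 28 C9 ketone
Product: 29 (9S)-alcohol
Conditions: NaBH4, MeOH/THF, 0 °C to rt
Reagents that add atoms: none
Why: Borohydride reduction under Felkin–Anh control, in which the segment C7–C8–C9–C10 stays extended, the C8–OSi bond stands perpendicular to the carbonyl and hydride attacks anti to it to give 9S, while the tertiary amide is neither reduced nor able to lactonise on O9.

Step 23
Reactants: 29 (9S)-alcohol
Product: 30 2,8,9-triol
Conditions: TBAF, THF, 0 °C to rt
Reagents that add atoms: none
Why: Fluoride cleaves both silyl ethers at room temperature whereas SEM ethers need forcing conditions, and an amide enolate is too poor a leaving group for retro-aldol cleavage.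

Step 24
Reactants: 30 triol
Product: 31 2,9-diacetate
Conditions: Ac2O, DMAP, pyridine, rt
Reagents that add atoms: acetic anhydride CC(=O)OC(C)=O
Why: DMAP-catalysed acylation esterifies the two secondary alcohols and leaves the hindered tertiary C8 hydroxyl free.

Step 25
Reactants: 31 diacetate
Product: 32 12-alcohol
Conditions: MgBr2·OEt2, MeNO2, Et2O, rt
Reagents that add atoms: none
Why: Magnesium bromide chelates the two acetal oxygens of the SEM group and cleaves it under mild conditions that esters and the isopropylidene acetal should survive.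

Step 26
Reactants: 32 12-alcohol
Product: 33 12-propionate
Conditions: (EtCO)2O, DMAP, Et3N, CH2Cl2, 0 °C
Reagents that add atoms: propionic anhydride CCC(=O)OC(=O)CC
Why: DMAP-catalysed acylation of the only free secondary alcohol places the propionate on O12 with retention.

Step 27
Reactants: 33 12-propionate
Product: 35 γ-lactone 6-alcohol (enyne), via triol amide 34 (not isolated)
Conditions: TFA/H2O/CH2Cl2, 0 °C to rt
Reagents that add atoms: none
Why: Acid hydrolysis of the acetonide frees O6 and O7, and the γ-hydroxy amide then closes by five-membered (5-exo-trig) lactonisation on O7 in preference to the six-membered alternative on O6, with no stereocentre touched.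

Step 28
Reactants: 35 γ-lactone 6-alcohol (enyne)
Product: 36 (3Z)-diene 6-alcohol
Conditions: H2 (1 atm), Pd/CaCO3 poisoned with Pb(OAc)2 (Lindlar catalyst), quinoline, EtOAc, rt
Reagents that add atoms: none
Why: Lindlar semihydrogenation adds hydrogen syn to the strained ring alkyne faster than to any alkene and gives the 3Z-alkene of the diene.

Step 29
Reactants: 36 (3Z)-diene 6-alcohol
Product: 37 CNP0305105.1 (target)
Conditions: PPh3, Cl3CC(O)CCl3, CH2Cl2, −20 to 0 °C
Reagents that add atoms: hexachloroacetone O=C(C(Cl)(Cl)Cl)C(Cl)(Cl)Cl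
Why: Appel-type chlorination with triphenylphosphine and hexachloroacetone, the variant known to give unrearranged chlorides from secondary allylic alcohols, displaces the oxyphosphonium group by SN2 with inversion and sets 6S, while the tertiary C8 hydroxyl does not react.

**Compound list**
1 | propargyl alcohol | C#CCO | starting material
2 | alkenylmagnesium alkoxide, (Z)-BrMgCH=C(CH3)CH2OMgBr | Br[Mg]/C=C(/C)CO[Mg]Br | intermediate
3 | (Z)-3-iodo-2-methylprop-2-en-1-ol | I/C=C(/C)CO | intermediate
4 | (Z)-triethyl[(3-iodo-2-methylprop-2-enyl)oxy]silane | I/C=C(/C)CO[Si](CC)(CC)CC | intermediate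
5 | Z-alkenyllithium from 4 | [Li]/C=C(/C)CO[Si](CC)(CC)CC | intermediate
6 | (Z)-3-methyl-4-(triethylsilyloxy)but-2-enal | O=C/C=C(/C)CO[Si](CC)(CC)CC | intermediate
7 | allyl alcohol | C=CCO | starting material
8 | allyl SEM ether | C=CCOCOCC[Si](C)(C)C | intermediate
9 | (Z)-γ-(SEM-oxy)allyldiisopinocampheylborane | C[Si](C)(C)CCOCO/C=C\CB([C@H]1C[C@H]2C[C@@H]([C@@H]1C)C2(C)C)[C@H]1C[C@H]2C[C@@H]([C@@H]1C)C2(C)C | intermediate
10 | (3S,4S,5Z)-6-methyl-3-(SEM-oxy)-7-(triethylsilyloxy)hepta-1,5-dien-4-ol | C=C[C@H](OCOCC[Si](C)(C)C)[C@@H](O)/C=C(/C)CO[Si](CC)(CC)CC | intermediate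
11 | O13-acrylate of 10 | C=C[C@H](OCOCC[Si](C)(C)C)[C@@H](OC(=O)C=C)/C=C(/C)CO[Si](CC)(CC)CC | intermediate
12 | (5S,6S)-5-(SEM-oxy)-6-alkenyl-5,6-dihydro-2H-pyran-2-one | O=C1C=C[C@H](OCOCC[Si](C)(C)C)[C@@H](O1)/C=C(/C)CO[Si](CC)(CC)CC | intermediate
13 | (4R,5S,6S)-4-methyl δ-lactone | O=C1C[C@@H](C)[C@H](OCOCC[Si](C)(C)C)[C@@H](O1)/C=C(/C)CO[Si](CC)(CC)CC | intermediate
14 | Z-enal lactone | O=C1C[C@@H](C)[C@H](OCOCC[Si](C)(C)C)[C@@H](O1)/C=C(/C)C=O | intermediate
15 | (2R)-propargylic alcohol lactone | O=C1C[C@@H](C)[C@H](OCOCC[Si](C)(C)C)[C@@H](O1)/C=C(/C)[C@@H](O)C#CC | intermediate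
16 | O2-TBS ether lactone | O=C1C[C@@H](C)[C@H](OCOCC[Si](C)(C)C)[C@@H](O1)/C=C(/C)[C@@H](O[Si](C)(C)C(C)(C)C)C#CC | intermediate
17 | cyclic ketene acetal diphenyl phosphate | O=P(Oc1ccccc1)(Oc1ccccc1)OC1=C[C@@H](C)[C@H](OCOCC[Si](C)(C)C)[C@@H](O1)/C=C(/C)[C@@H](O[Si](C)(C)C(C)(C)C)C#CC | intermediate
18 | 6-(trimethylstannyl)dihydropyran | C[Sn](C)(C)C1=C[C@@H](C)[C@H](OCOCC[Si](C)(C)C)[C@@H](O1)/C=C(/C)[C@@H](O[Si](C)(C)C(C)(C)C)C#CC | intermediate
19 | dimethyl (4S,5S)-2,2-dimethyl-1,3-dioxolane-4,5-dicarboxylate | COC(=O)[C@H]1OC(C)(C)O[C@@H]1C(=O)OC | starting material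
20 | (4S,5S)-bis-Weinreb amide | CON(C)C(=O)[C@H]1OC(C)(C)O[C@@H]1C(=O)N(C)OC | intermediate
21 | ynone Weinreb amide | CC#CC(=O)[C@H]1OC(C)(C)O[C@@H]1C(=O)N(C)OC | intermediate
22 | enyne Weinreb amide | CC#CC(=C)[C@H]1OC(C)(C)O[C@@H]1C(=O)N(C)OC | intermediate
23 | C9-lithiated dihydropyran | [Li]C1=C[C@@H](C)[C@H](OCOCC[Si](C)(C)C)[C@@H](O1)/C=C(/C)[C@@H](O[Si](C)(C)C(C)(C)C)C#CC | intermediate
24 | C8 ketone (6-acyl dihydropyran diyne) | CC#CC(=C)[C@H]1OC(C)(C)O[C@@H]1C(=O)C1=C[C@@H](C)[C@H](OCOCC[Si](C)(C)C)[C@@H](O1)/C=C(/C)[C@@H](O[Si](C)(C)C(C)(C)C)C#CC | intermediate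
25 | aldol adduct (tertiary C8 alcohol, dimethylamide) | CC#CC(=C)[C@H]1OC(C)(C)O[C@@H]1[C@@](O)([C@@H](C)C(=O)N(C)C)C1=C[C@@H](C)[C@H](OCOCC[Si](C)(C)C)[C@@H](O1)/C=C(/C)[C@@H](O[Si](C)(C)C(C)(C)C)C#CC | intermediate
26 | O8-triethylsilyl ether diyne | CC#CC(=C)[C@H]1OC(C)(C)O[C@@H]1[C@@](O[Si](CC)(CC)CC)([C@@H](C)C(=O)N(C)C)C1=C[C@@H](C)[C@H](OCOCC[Si](C)(C)C)[C@@H](O1)/C=C(/C)[C@@H](O[Si](C)(C)C(C)(C)C)C#CC | intermediate
27 | 2,6-bridged dihydropyran, twelve-membered enyne ring | C=C1C#C[C@H](O[Si](C)(C)C(C)(C)C)/C(C)=C\[C@@H]2OC(=C[C@@H](C)[C@@H]2OCOCC[Si](C)(C)C)[C@](O[Si](CC)(CC)CC)([C@@H](C)C(=O)N(C)C)[C@H]2OC(C)(C)O[C@H]12 | intermediate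
28 | bicyclic C9 ketone (ten-membered cycloenyne, trans-fused cyclohexene) | C=C1C#C[C@H](O[Si](C)(C)C(C)(C)C)[C@@]2(C)C=C[C@@H](OCOCC[Si](C)(C)C)[C@H](C)[C@@H]2C(=O)[C@](O[Si](CC)(CC)CC)([C@@H](C)C(=O)N(C)C)[C@H]2OC(C)(C)O[C@H]12 | intermediate
29 | (9S)-alcohol | C=C1C#C[C@H](O[Si](C)(C)C(C)(C)C)[C@@]2(C)C=C[C@@H](OCOCC[Si](C)(C)C)[C@H](C)[C@@H]2[C@H](O)[C@](O[Si](CC)(CC)CC)([C@@H](C)C(=O)N(C)C)[C@H]2OC(C)(C)O[C@H]12 | intermediate
30 | 2,8,9-triol | C=C1C#C[C@H](O)[C@@]2(C)C=C[C@@H](OCOCC[Si](C)(C)C)[C@H](C)[C@@H]2[C@H](O)[C@](O)([C@@H](C)C(=O)N(C)C)[C@H]2OC(C)(C)O[C@H]12 | intermediate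
31 | 2,9-diacetate | C=C1C#C[C@H](OC(C)=O)[C@@]2(C)C=C[C@@H](OCOCC[Si](C)(C)C)[C@H](C)[C@@H]2[C@H](OC(C)=O)[C@](O)([C@@H](C)C(=O)N(C)C)[C@H]2OC(C)(C)O[C@H]12 | intermediate
32 | 12-alcohol | C=C1C#C[C@H](OC(C)=O)[C@@]2(C)C=C[C@@H](O)[C@H](C)[C@@H]2[C@H](OC(C)=O)[C@](O)([C@@H](C)C(=O)N(C)C)[C@H]2OC(C)(C)O[C@H]12 | intermediate
33 | 12-propionate | C=C1C#C[C@H](OC(C)=O)[C@@]2(C)C=C[C@@H](OC(=O)CC)[C@H](C)[C@@H]2[C@H](OC(C)=O)[C@](O)([C@@H](C)C(=O)N(C)C)[C@H]2OC(C)(C)O[C@H]12 | intermediate
34 | triol amide (6,7,8-triol) | C=C1C#C[C@H](OC(C)=O)[C@@]2(C)C=C[C@@H](OC(=O)CC)[C@H](C)[C@@H]2[C@H](OC(C)=O)[C@](O)([C@@H](C)C(=O)N(C)C)[C@@H](O)[C@@H]1O | intermediate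
35 | γ-lactone 6-alcohol (enyne) | C=C1C#C[C@H](OC(C)=O)[C@@]2(C)C=C[C@@H](OC(=O)CC)[C@H](C)[C@@H]2[C@H](OC(C)=O)[C@]2(O)[C@@H](C)C(=O)O[C@H]2[C@@H]1O | intermediate
36 | (3Z)-diene 6-alcohol | C=C1/C=C\[C@H](OC(C)=O)[C@@]2(C)C=C[C@@H](OC(=O)CC)[C@H](C)[C@@H]2[C@H](OC(C)=O)[C@]2(O)[C@@H](C)C(=O)O[C@H]2[C@@H]1O | intermediate
37 | CNP0305105.1 | C=C1/C=C\[C@H](OC(C)=O)[C@@]2(C)C=C[C@@H](OC(=O)CC)[C@H](C)[C@@H]2[C@H](OC(C)=O)[C@]2(O)[C@@H](C)C(=O)O[C@H]2[C@H]1Cl | target

Total step count: 29. Longest linear sequence: 25 steps (steps 1–3, 5–13, 17–29).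

**Steps most likely to fail**

Step 21. The rearrangement has to build a quaternary carbon through a boat transition state. It may therefore be slower than thermal breakdown of the substrate, for example retro-hetero-Diels–Alder opening of the dihydropyran or loss of acetal and silyl groups.

The fallback sets out from 27 and replaces the neutral pericyclic reaction by the known organoaluminium-promoted Claisen rearrangement. Al(i-Bu)3 in toluene from −40 °C to rt binds the ring oxygen, and the charge-accelerated shift runs far below the thermal range. The aluminium-bound ketone is reduced at once by β-hydride transfer from the outer face. Steps 21 and 22 merge and the route is rejoined at 29. This fallback makes no new compound F0.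

Step 22. The ketone lies between a quaternary and a tertiary carbon, so reduction may be sluggish, and external hydride may attack the wrong face if the ring does not adopt the assumed extended conformation.

The fallback sets out from 28 and switches from external to internal hydride delivery. TBAF in THF removes both silyl groups to give the 2,8-dihydroxy 9-ketone F1. Me4NBH(OAc)3 in MeCN/AcOH at −20 °C then binds to the C8 hydroxyl and delivers hydride syn to the C8–O bond, the face opposite to the one reached by Felkin–Anh attack in any given conformer. The product is triol 30, where the route is rejoined.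

Step 29. The activated allylic alcohol may react by allylic transposition (chloride attack at C16) or by ionisation with loss of configuration, instead of by direct displacement.

The fallback sets out from 36 and uses the transposition on purpose. SOCl2 in Et2O at 0 °C (SNi′) should give the transposed primary allylic chloride F2. Sodium phenylselenide (PhSeSePh, NaBH4, EtOH) displaces the chloride to give the primary allylic selenide F3. N-chlorosuccinimide in CH2Cl2 at 0 °C chlorinates selenium and triggers the known [2,3]-sigmatropic shift. That shift returns chlorine to C6 from the outer face and restores the C5=C16 methylene, giving 37.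

**Further compounds**
F0 | step 21 | none | none
F1 | step 22 | 2,8-dihydroxy 9-ketone | C=C1C#C[C@H](O)[C@@]2(C)C=C[C@@H](OCOCC[Si](C)(C)C)[C@H](C)[C@@H]2C(=O)[C@](O)([C@@H](C)C(=O)N(C)C)[C@H]2OC(C)(C)O[C@H]12
F2 | step 29 | transposed primary allylic chloride (16-chloro-3Z,5-diene, C4 and C7 cis on C5=C6) | ClCC1/C=C\[C@H](OC(C)=O)[C@@]2(C)C=C[C@@H](OC(=O)CC)[C@H](C)[C@@H]2[C@H](OC(C)=O)[C@]2(O)[C@@H](C)C(=O)O[C@H]2\C=1
F3 | step 29 | primary allylic selenide (16-phenylselanyl-3Z,5-diene) | c1ccccc1[Se]CC1/C=C\[C@H](OC(C)=O)[C@@]2(C)C=C[C@@H](OC(=O)CC)[C@H](C)[C@@H]2[C@H](OC(C)=O)[C@]2(O)[C@@H](C)C(=O)O[C@H]2\C=1
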